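An enzyme at 10 µM cannot take a charge of 0.10 M in a single pass, since it stands far below that charge, so each enzyme molecule has to turn over many times, and I count those turnovers.

common to all: enzyme 10 µM

| flask | starting material | second substrate | remark | time |
|---|---|---|---|---|
| delta | 0.032 M | 0.40 M | run made earlier |  |
| theta | 0.089 M | 0.40 M | run made earlier |  |
| grey | 0.040 M | 0.400 M |  | 2.5 d |
| green | 0.060 M | 0.400 M |  | 2.5 d |
| ochre | 0.10 M | 0.400 M |  | 2.5 d |

The recipes differ in their starting material, so grey asks 4000 turnovers of each enzyme, green 6000 and ochre 10000, and in each recipe the starting material is the limiting reagent, lying below the second substrate. But a count of turnovers means nothing without a speed, so I go to the readings.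

| delta: time / d | delta: product / % | theta: time / d | theta: product / % |
|---|---|---|---|
| 0.500 | 100.3 | 0.208 | 54.3 |
| 1.04 | 100.1 | 0.417 | 88.5 |
| 1.67 | 100.6 | 0.625 | 98.8 |
| 2.08 | 99.6 | 1.25 | 100.4 |
| 2.50 | 100.1 | 2.50 | 99.7 |

(scatter of a reading: 0.5 percentage points)

- [product] at the end for grey, green, ochre, in this order
- how the row runs (rises, then falls / falls all the way / falls, then rises / hardly changes / rises all the way)

- "hardly changes" means that all values lie within two and a half points (for a concentration: within two and a half percent of the largest)

Delta already shows 100.3% at its first reading, 0.500 d, so it gives me no speed. But theta reaches 98.8% at 0.625 d and still reads 99.7% at 2.50 d, so by my own reckoning it gives, as a figure read off scattered readings, 14100 d⁻¹, the whole-run turnover rate, which I define as product made per enzyme charged and per time up to the reading where theta is practically finished, slow tail included. Dividing ochre's 10000 turnovers by this rate gives an estimated clearing time of 0.711 d, shorter than the 2.5 d allowed by a factor of 3.52, but ochre's charge lies beyond theta's by a factor of 1.12, so this is a modest extrapolation, and I commit to full conversion in grey, green and ochre.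

The forecast gives 0.04 M, 0.06 M and 0.1 M, a row that rises all the way, reasoning by saturation kinetics rather than by my count: “At 0.10 M, complete conversion should take about one day or less, well inside 2.5 d.” Its day stands beside my 0.711 d.

The flask gives 0.0400 M, 0.0600 M and 0.100 M, a row that rises all the way.

    starting material + enzyme ⇌ starting complex (K = 11.0 M⁻¹, k = 9.60 × 10⁵ M⁻¹ h⁻¹)
    ternary complex → enzyme + product (k = 1500 h⁻¹)
    second substrate + starting complex ⇌ ternary complex (K = 18.0 M⁻¹, k = 78000 M⁻¹ h⁻¹)
    second substrate ⇌ dormant form (K = 0.130, k = 0.160 h⁻¹)

My estimated clearing time for ochre, 0.711 d, falls before 1.25 d, when ochre stands at >99.9% product. Green's 6000 turnovers at the whole-run turnover rate of 14100 d⁻¹ come by my estimate to 0.426 d, and at 1.25 d green stands at >99.9% product.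

Readings and results were computed from invented constants, noise included.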